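# Proposed synthesis of (2S,3S,4S,5R)-2,5-bis(4-hydroxy-3,5-dimethoxyphenyl)-3,4-dimethyloxolane (24) by rhodium-carbene C–H insertion

## Analysis of the target

Target 24 is a 2,5-diaryl-3,4-dimethyloxolane, a tetrahydrofuran lignan carrying two identical 4-hydroxy-3,5-dimethoxyphenyl groups on its single ring (O1, C2–C5). All four ring carbons are stereocentres, (2S,3S,4S,5R): the aryl groups are cis across the ring oxygen, the methyl groups are trans, the C2 aryl group is trans to the C3 methyl group and the C5 aryl group is cis to the C4 methyl group. This trans,trans,cis pattern removes all symmetry, so the two halves are not equivalent and a symmetric dimerisation cannot deliver the molecule. Both ring C–O bonds are benzylic and para-oxygenated, so they ionise under acid (epimerisation at C2 or C5, ring opening) and can be hydrogenolysed; the free phenols are easily oxidised and are therefore carried as benzyl ethers. The difficulty is four adjacent stereocentres on a five-membered ring with no directing group other than the ether oxygen, including a C4/C5 cis pair that has to be made under kinetic control. The strategy rests on C5, which is benzylic, bound to O1 and adjacent to C4. If O1 is first alkylated with the arylmethyl group that becomes C5, the ring closes by forming C4–C5 through insertion of a C4 carbene into that benzylic C–H bond. The C4 methyl group is carried through this step as the ester that stabilises the diazo precursor.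

## Retrosynthetic reasoning

**24 to 23.** Only the two phenolic O–H bonds are addressed. Benzyl ethers are inert to hydride, base, borane and the carbene chemistry, and come off last under neutral conditions. The forward step has to remove two aryl benzyl ethers without touching the benzylic C–O bonds of the ring.

**23 to 20 (through 22 and 21).** No skeletal bond is cut. The C4 methyl group is traced back to a methoxycarbonyl group, because a carbene at C4 needs an acceptor substituent for a handleable diazo precursor, and an ester is the smallest acceptor that can be taken down to CH3. The forward sequence (ester to carbinol, sulfonate, hydride displacement) must not epimerise C4, which is acidic only in 20.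

**20 to 19.** The C4–C5 bond is cut. C5–H is the most activated C–H bond in the open chain, and opening the ring here leaves only the anti C2/C3 pair to acyclic control. O1–C5 becomes an ordinary ether bond. Cutting C2–C3 or C3–C4 instead would leave three centres to be set on a ring or by less direct means. The gain is the ring, one C–C bond and two stereocentres in one step. The forward reaction must prefer 1,5 insertion over hydride shift, place the C5 aryl group cis to the C2 aryl group, and place the C4 ester trans to the C3 methyl group.

**19 to 17.** The diazo group is removed to give a CH2 group alpha to the ester. A plain ester is not acidic enough for direct diazo transfer, so the forward step activates it temporarily by C-trifluoroacetylation and loses that group during the transfer.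

**17 to 12 (through 16 and 14).** The ester carbon is traced to the terminal carbon of a vinyl group by anti-Markovnikov hydration and oxidation; no stereocentre is involved. The O1 ether must already be in place, because a free hydroxy acid at this stage would lactonise.

**12 to 11 and 5.** The O1–C5 ether bond is cut (Williamson etherification). Bromide 5 comes from alcohol 4 and so from aldehyde 3, which means both aryl groups derive from the same aldehyde.

**11 to 3 and 6.** The C2–C3 bond is cut. An anti-selective, reagent-controlled crotylboration sets C2 and C3 together. It is the only step that introduces absolute configuration.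

**3 to 1 and 2.** O-Benzylation of the hindered phenol.

## Alternatives that were turned down

Alternative 1: ylide annulation.
- Disconnection: C2–C3 and O1–C2 are cut together, giving the aryl tigloyl ketone A1 and a chiral arylmethyl sulfonium salt A2.
- Forward key step: the ylide of A2 (enantiomer giving the 2S,3S product) adds to the beta carbon of A1, and the enolate oxygen displaces the sulfide at the benzylic carbon to close the 2,3-trans dihydrofuran A3. Hydrogenation of C4=C5 would follow.
- For: it is the shortest plan. Both fragments are one or two steps from 3, and the ring, C2 and C3 arise in one operation with the natural trans relationship.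
- Against: semi-stabilised benzylic ylides usually close through the enolate carbon (three-membered ring) or add to the carbonyl group. Closure through oxygen is favoured only for strongly stabilised enolates, and the alpha,beta-dimethyl enone is a poor acceptor. C4 and C5 would then depend on hydrogenating a tetrasubstituted, acid-sensitive enol ether from the face that carries the C3 methyl group. The forcing conditions this needs also threaten the benzylic ring C–O bonds.
- Comparison: Alternative 1 is better on step count and convergence. The chosen route sets C4 and C5 in the bond-forming event itself, with retention at C5, and takes its absolute configuration from a dependable crotylation instead of an ylide whose enantiocontrol in this mode is uncertain.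

Alternative 2: donor–acceptor cyclopropane annulation.
- Disconnection: O1–C5 and C2–C3 are cut, with C3 as a malonate carbon, giving the trans cyclopropane diester A4 and aldehyde 3.
- Forward key step: Sn(OTf)2 coordinates the geminal diester of A4, the carbonyl oxygen of 3 attacks the aryl-bearing carbon with inversion, and the malonate carbon then closes on the oxocarbenium carbon to give A5.
- For: ring closure is stereospecific and places the two aryl groups cis. Inversion turns the trans cyclopropane into the C4/C5 cis relationship, and 3 is used directly. On predictability of the ring-forming step it is probably stronger than the chosen key step.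
- Against: A4 must be made enantioenriched, and electron-rich aryl donors open reversibly under Lewis acid, which erodes optical purity. C3 emerges quaternary, so one ester must be excised thermally, the C3 configuration set by equilibration, and the remaining ester reduced to methyl. That is the same three-step tail as the chosen route plus a decarboxylation.
- Comparison: the chosen route offers a configurationally stable precursor, no carbon to remove, and C3 fixed from the outset.

Key step: step 10

## Route

Notation: Ar = 4-(benzyloxy)-3,5-dimethoxyphenyl; Ipc = isopinocampheyl derived from (+)-α-pinene; PTTL = N-phthaloyl-tert-leucinate; ring positions are numbered as in the target.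

Assumption: Rh2(S-PTTL)4 is taken as the catalyst enantiomer whose ligand shell cooperates with the C2/C3 bias of 19; should the two oppose each other, Rh2(R-PTTL)4 is used in step 10 with nothing else changed.

Step 1
Reactants: 1 syringaldehyde (4-hydroxy-3,5-dimethoxybenzaldehyde); 2 benzyl bromide
Product: 3 4-(benzyloxy)-3,5-dimethoxybenzaldehyde
Conditions: K2CO3, DMF, 60 °C
Reagents that add atoms: none
Why: Williamson O-alkylation of the phenoxide; the aldehyde is untouched and the hindered phenol still reacts cleanly with a benzylic halide in a dipolar aprotic solvent.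

Step 2
Reactants: 3 4-(benzyloxy)-3,5-dimethoxybenzaldehyde
Product: 4 [4-(benzyloxy)-3,5-dimethoxyphenyl]methanol
Conditions: NaBH4, MeOH, 0 °C
Reagents that add atoms: none
Why: Borohydride reduction of an aryl aldehyde to the benzylic alcohol; the ether groups are inert.

Step 3
Reactants: 4 [4-(benzyloxy)-3,5-dimethoxyphenyl]methanol
Product: 5 2-(benzyloxy)-5-(bromomethyl)-1,3-dimethoxybenzene
Conditions: PBr3, Et2O, 0 °C
Reagents that add atoms: phosphorus tribromide (BrP(Br)Br)
Why: Conversion of a benzylic alcohol into the bromide through its phosphite ester; the bromide is used promptly because electron-rich benzylic halides are reactive.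

Step 4
Reactants: 3 4-(benzyloxy)-3,5-dimethoxybenzaldehyde; 6 trans-2-butene
Product: 11 (1S,2S)-1-Ar-2-methylbut-3-en-1-ol, via (E)-but-2-enylpotassium 7 (not isolated), via potassium (E)-but-2-enyl(methoxy)bis(Ipc)borate 8 (not isolated), via (E)-but-2-enylbis(Ipc)borane 9 (not isolated), via bis(Ipc)borinate ester 10 (not isolated)
Conditions: 6, KOC(CH3)3, n-BuLi, THF, −78 to −45 °C; (−)-Ipc2BOMe, −78 °C; BF3·OEt2; 3, −78 °C; then NaOH, H2O2, 0 °C to rt
Reagents that add atoms: none
Why: Brown crotylboration through a closed chair Zimmerman–Traxler transition state, in which the E geometry of the crotylborane becomes the anti relationship of C2 and C3. The isopinocampheyl groups from (+)-α-pinene direct the crotyl group to the Si face of the aldehyde, which corresponds to the (1S,2S) alcohol; low temperature prevents E/Z scrambling of the crotyl metal species.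

Step 5
Reactants: 11 (1S,2S)-1-Ar-2-methylbut-3-en-1-ol; 5 2-(benzyloxy)-5-(bromomethyl)-1,3-dimethoxybenzene
Product: 12 (1S,2S)-1-Ar-1-(Ar-methoxy)-2-methylbut-3-ene
Conditions: NaH, Bu4NI (cat.), THF–DMF, 0 °C to rt
Reagents that add atoms: none
Why: Williamson etherification of the secondary alkoxide with a reactive benzylic bromide, with iodide catalysis; no stereocentre is involved and the basic medium avoids ionising the benzylic carbinol.

Step 6
Reactants: 12 (1S,2S)-1-Ar-1-(Ar-methoxy)-2-methylbut-3-ene
Product: 14 (3S,4S)-4-Ar-4-(Ar-methoxy)-3-methylbutan-1-ol, via B-alkyl-9-borabicyclo[3.3.1]nonane 13 (not isolated)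
Conditions: 9-BBN, THF, 0 °C to rt; then NaOH, H2O2, 0 °C
Reagents that add atoms: hydrogen peroxide (OO)
Why: Anti-Markovnikov hydroboration of the monosubstituted alkene with a bulky dialkylborane, then oxidation of the C–B bond; the terminal carbon becomes CH2OH and no stereocentre is created.

Step 7
Reactants: 14 (3S,4S)-4-Ar-4-(Ar-methoxy)-3-methylbutan-1-ol
Product: 16 (3S,4S)-4-Ar-4-(Ar-methoxy)-3-methylbutanoic acid, via aldehyde 15 (not isolated)
Conditions: TEMPO (cat.), PhI(OAc)2, MeCN–H2O, rt
Reagents that add atoms: water (O)
Why: Oxoammonium-catalysed oxidation of the primary alcohol to the aldehyde, whose hydrate is oxidised further to the acid; the catalytic oxidant is mild enough to spare the electron-rich arenes and benzylic ethers, and C3 is not adjacent to the carbonyl group.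

Step 8
Reactants: 16 (3S,4S)-4-Ar-4-(Ar-methoxy)-3-methylbutanoic acid
Product: 17 methyl (3S,4S)-4-Ar-4-(Ar-methoxy)-3-methylbutanoate
Conditions: MeI, K2CO3, DMF, rt
Reagents that add atoms: iodomethane (CI)
Why: O-Alkylation of the carboxylate; no other nucleophilic site is present.

Step 9
Reactants: 17 methyl (3S,4S)-4-Ar-4-(Ar-methoxy)-3-methylbutanoate
Product: 19 methyl (3S,4S)-4-Ar-4-(Ar-methoxy)-2-diazo-3-methylbutanoate, via 2-trifluoroacetyl ester 18 (not isolated)
Conditions: LiN(SiMe3)2, THF, −78 °C; CF3CO2CH2CF3; then 4-acetamidobenzenesulfonyl azide, Et3N, H2O, MeCN, rt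
Reagents that add atoms: 4-acetamidobenzenesulfonyl azide (CC(=O)Nc1ccc(cc1)S(=O)(=O)N=[N+]=[N-])
Why: Detrifluoroacetylative diazo transfer: the ester enolate is C-acylated to an activated 1,3-dicarbonyl compound, which accepts the diazo group from the sulfonyl azide and expels the trifluoroacetyl group as the N-acyl sulfonamide. C3 is beta to the ester and C2 is not acidic, so neither centre is at risk.

Step 10
Reactants: 19 methyl (3S,4S)-4-Ar-4-(Ar-methoxy)-2-diazo-3-methylbutanoate
Product: 20 methyl (2R,3S,4S,5S)-2,5-bis(Ar)-4-methyloxolane-3-carboxylate (in target numbering the ester sits on C4, cis to the C5 aryl group and trans to the C3 methyl group)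
Conditions: Rh2(S-PTTL)4 (2 mol%), toluene, 4 Å MS, −78 to −40 °C
Reagents that add atoms: none
Why: The dirhodium tetrakis[N-phthaloyl-(S)-tert-leucinate] complex takes up the diazo carbon and loses N2 to give an electrophilic rhodium carbene at C4, which inserts into one benzylic C–H bond of the Ar-CH2–O group through a concerted, hydride-transfer-like three-centre transition state, forming C4–C5 with retention at C5 and releasing the catalyst. The closest known reaction type is the dirhodium-carboxylate-catalysed intramolecular 1,5 C–H insertion of alpha-diazo esters next to an ether oxygen, which gives cis-2-aryl-3-carboxylate oxacycles with this catalyst class. The oxolane closes by C–C bond formation between C4 and C5 in a five-membered, envelope-like transition state; this mode is favoured because only this C–H bond is both within reach and doubly activated (benzylic and alpha to oxygen, on an electron-rich arene). C5 is set by which of the two diastereotopic benzylic hydrogens is replaced: the new aryl group should take the pseudo-equatorial position on the face of the C2 aryl group, giving the 2,5-cis arrangement. C4 is set by the orientation of the carbene ester, which should lie anti to the adjacent C3 methyl group; this is also the side cis to the C5 aryl group, the kinetic outcome normally seen for benzylic ether insertion, so substrate bias and intrinsic preference point the same way and the ligand shell only has to reinforce them. The step needs chemoselectivity over 1,2-hydride shift from C3 to the unsaturated ester and over attack of the carbene on the ortho position of the C2 aryl ring. The bulky phthalimido carboxylate ligands and the low temperature disfavour the hydride shift, and the strongly hydridic benzylic ether C–H bond favours insertion over aromatic substitution.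

Step 11
Reactants: 20 methyl (2R,3S,4S,5S)-2,5-bis(Ar)-4-methyloxolane-3-carboxylate
Product: 21 [(2R,3R,4S,5S)-2,5-bis(Ar)-4-methyloxolan-3-yl]methanol
Conditions: LiAlH4, THF, 0 °C
Reagents that add atoms: none
Why: Hydride reduction of the ester to the primary alcohol; addition to the carbonyl group is much faster than enolisation at 0 °C, so C4 keeps its configuration (the descriptor changes only through priority rules).

Step 12
Reactants: 21 [(2R,3R,4S,5S)-2,5-bis(Ar)-4-methyloxolan-3-yl]methanol
Product: 22 [(2R,3R,4S,5S)-2,5-bis(Ar)-4-methyloxolan-3-yl]methyl methanesulfonate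
Conditions: MsCl, Et3N, CH2Cl2, 0 °C
Reagents that add atoms: methanesulfonyl chloride (CS(=O)(=O)Cl)
Why: Sulfonylation of a primary alcohol under buffered basic conditions that do not endanger the acid-sensitive ring.

Step 13
Reactants: 22 [(2R,3R,4S,5S)-2,5-bis(Ar)-4-methyloxolan-3-yl]methyl methanesulfonate
Product: 23 (2S,3S,4S,5R)-2,5-bis(Ar)-3,4-dimethyloxolane
Conditions: LiEt3BH, THF, 0 °C to rt
Reagents that add atoms: none
Why: SN2 displacement of the primary sulfonate by a powerful, weakly basic hydride donor converts CH2OMs into CH3; the reaction takes place at the exocyclic carbon, so no ring stereocentre is touched.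

Step 14
Reactants: 23 (2S,3S,4S,5R)-2,5-bis(Ar)-3,4-dimethyloxolane
Product: 24 4,4'-[(2S,3S,4S,5R)-3,4-dimethyloxolane-2,5-diyl]bis(2,6-dimethoxyphenol)
Conditions: H2 (1 atm), Pd/C, EtOAc, rt
Reagents that add atoms: none
Why: Hydrogenolysis of aryl benzyl ethers, which is much faster than cleavage of the dialkyl benzylic C–O bonds of the ring in a neutral, non-protic solvent; the reaction is stopped as soon as the benzyl groups are gone.

## Compound list

(Ar = 4-(benzyloxy)-3,5-dimethoxyphenyl; Ipc = isopinocampheyl from (+)-α-pinene)

1 | syringaldehyde (4-hydroxy-3,5-dimethoxybenzaldehyde) | COc1cc(C=O)cc(OC)c1O | starting material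
2 | benzyl bromide | BrCc1ccccc1 | starting material
3 | 4-(benzyloxy)-3,5-dimethoxybenzaldehyde | COc1cc(C=O)cc(OC)c1OCc1ccccc1 | intermediate
4 | [4-(benzyloxy)-3,5-dimethoxyphenyl]methanol | COc1cc(CO)cc(OC)c1OCc1ccccc1 | intermediate
5 | 2-(benzyloxy)-5-(bromomethyl)-1,3-dimethoxybenzene | COc1cc(CBr)cc(OC)c1OCc1ccccc1 | intermediate
6 | trans-2-butene | C/C=C/C | starting material
7 | (E)-but-2-enylpotassium | C/C=C/[CH2-].[K+] | intermediate
8 | potassium (E)-but-2-enyl(methoxy)bis(Ipc)borate | C/C=C/C[B-](OC)([C@@H]1C[C@@H]2C[C@H]([C@H]1C)C2(C)C)[C@@H]1C[C@@H]2C[C@H]([C@H]1C)C2(C)C.[K+] | intermediate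
9 | (E)-but-2-enylbis(Ipc)borane | C/C=C/CB([C@@H]1C[C@@H]2C[C@H]([C@H]1C)C2(C)C)[C@@H]1C[C@@H]2C[C@H]([C@H]1C)C2(C)C | intermediate
10 | (1S,2S)-1-Ar-2-methylbut-3-enyl bis(Ipc)borinate | C=C[C@H](C)[C@H](OB([C@@H]1C[C@@H]2C[C@H]([C@H]1C)C2(C)C)[C@@H]1C[C@@H]2C[C@H]([C@H]1C)C2(C)C)c1cc(OC)c(OCc2ccccc2)c(OC)c1 | intermediate
11 | (1S,2S)-1-Ar-2-methylbut-3-en-1-ol | C=C[C@H](C)[C@H](O)c1cc(OC)c(OCc2ccccc2)c(OC)c1 | intermediate
12 | (1S,2S)-1-Ar-1-(Ar-methoxy)-2-methylbut-3-ene | C=C[C@H](C)[C@H](OCc1cc(OC)c(OCc2ccccc2)c(OC)c1)c1cc(OC)c(OCc2ccccc2)c(OC)c1 | intermediate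
13 | 9-[(3S,4S)-4-Ar-4-(Ar-methoxy)-3-methylbutyl]-9-borabicyclo[3.3.1]nonane | C1CC2CCCC(C1)B2CC[C@H](C)[C@H](OCc1cc(OC)c(OCc2ccccc2)c(OC)c1)c1cc(OC)c(OCc2ccccc2)c(OC)c1 | intermediate
14 | (3S,4S)-4-Ar-4-(Ar-methoxy)-3-methylbutan-1-ol | OCC[C@H](C)[C@H](OCc1cc(OC)c(OCc2ccccc2)c(OC)c1)c1cc(OC)c(OCc2ccccc2)c(OC)c1 | intermediate
15 | (3S,4S)-4-Ar-4-(Ar-methoxy)-3-methylbutanal | O=CC[C@H](C)[C@H](OCc1cc(OC)c(OCc2ccccc2)c(OC)c1)c1cc(OC)c(OCc2ccccc2)c(OC)c1 | intermediate
16 | (3S,4S)-4-Ar-4-(Ar-methoxy)-3-methylbutanoic acid | OC(=O)C[C@H](C)[C@H](OCc1cc(OC)c(OCc2ccccc2)c(OC)c1)c1cc(OC)c(OCc2ccccc2)c(OC)c1 | intermediate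
17 | methyl (3S,4S)-4-Ar-4-(Ar-methoxy)-3-methylbutanoate | COC(=O)C[C@H](C)[C@H](OCc1cc(OC)c(OCc2ccccc2)c(OC)c1)c1cc(OC)c(OCc2ccccc2)c(OC)c1 | intermediate
18 | methyl (3S,4S)-4-Ar-4-(Ar-methoxy)-3-methyl-2-(trifluoroacetyl)butanoate (C2 epimers and enol) | COC(=O)C(C(=O)C(F)(F)F)[C@H](C)[C@H](OCc1cc(OC)c(OCc2ccccc2)c(OC)c1)c1cc(OC)c(OCc2ccccc2)c(OC)c1 | intermediate
19 | methyl (3S,4S)-4-Ar-4-(Ar-methoxy)-2-diazo-3-methylbutanoate | COC(=O)C(=[N+]=[N-])[C@H](C)[C@H](OCc1cc(OC)c(OCc2ccccc2)c(OC)c1)c1cc(OC)c(OCc2ccccc2)c(OC)c1 | intermediate
20 | methyl (2R,3S,4S,5S)-2,5-bis(Ar)-4-methyloxolane-3-carboxylate | COc1cc([C@H]2O[C@@H](c3cc(OC)c(OCc4ccccc4)c(OC)c3)[C@@H](C(=O)OC)[C@@H]2C)cc(OC)c1OCc1ccccc1 | intermediate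
21 | [(2R,3R,4S,5S)-2,5-bis(Ar)-4-methyloxolan-3-yl]methanol | COc1cc([C@H]2O[C@@H](c3cc(OC)c(OCc4ccccc4)c(OC)c3)[C@@H](CO)[C@@H]2C)cc(OC)c1OCc1ccccc1 | intermediate
22 | [(2R,3R,4S,5S)-2,5-bis(Ar)-4-methyloxolan-3-yl]methyl methanesulfonate | COc1cc([C@H]2O[C@@H](c3cc(OC)c(OCc4ccccc4)c(OC)c3)[C@@H](COS(C)(=O)=O)[C@@H]2C)cc(OC)c1OCc1ccccc1 | intermediate
23 | (2S,3S,4S,5R)-2,5-bis(Ar)-3,4-dimethyloxolane | COc1cc([C@H]2O[C@@H](c3cc(OC)c(OCc4ccccc4)c(OC)c3)[C@@H](C)[C@@H]2C)cc(OC)c1OCc1ccccc1 | intermediate
24 | 4,4'-[(2S,3S,4S,5R)-3,4-dimethyloxolane-2,5-diyl]bis(2,6-dimethoxyphenol) | COc1cc([C@H]2O[C@@H](c3cc(OC)c(O)c(OC)c3)[C@@H](C)[C@@H]2C)cc(OC)c1O | target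

## Step count and least certain steps

Total: 14 steps. Longest linear sequence: 13 steps (steps 1–3 and 5–14, from 1 through bromide 5 to 24); step 4 is a one-step branch from 3 that supplies alcohol 11 for the union in step 5.

**Step 10 (key step).**
- What may go wrong: the carbene is diverted before it reaches the benzylic C–H bond, by 1,2-hydride shift from C3 or by attack on the electron-rich ortho position of the C2 aryl ring. If insertion does occur, control at C4 and C5 may be incomplete should ligand shell and substrate bias not cooperate.
- Why: an alkyl-substituted acceptor carbene is very electrophilic, carries a beta hydrogen and has an activated arene three atoms away.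

**Step 9.**
- What may go wrong: incomplete C-trifluoroacetylation of the beta-branched ester enolate (O-acylation or self-condensation), so that diazo transfer stalls. Simple esters are poorer substrates for this activation than ketones.
- Fallback (from 17 back to 19): the potassium enolate of 17 (KN(SiMe3)2, THF, −78 °C) is treated with 2,4,6-triisopropylbenzenesulfonyl azide and quenched with acetic acid, transferring an azide group to give methyl (3S,4S)-2-azido-4-Ar-4-(Ar-methoxy)-3-methylbutanoate F1. N-Succinimidyl 3-(diphenylphosphino)propanoate in THF–H2O, then NaHCO3, converts the azide through an acyl triazene into diazo ester 19.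

**Step 4.**
- What may go wrong: enantio- and diastereoselectivity erode through E/Z isomerisation of the crotyl metal species on warming, or through slow addition to the deactivated, electron-rich aldehyde.
- Fallback (from 4 back to 11, no new isolated compound): iridium-catalysed transfer-hydrogenative crotylation of benzylic alcohol 4 with but-3-en-2-yl acetate ([Ir(cod)Cl]2, the SEGPHOS enantiomer that gives the (1S,2S) product, 4-cyano-3-nitrobenzoic acid, Cs2CO3, THF, 90 °C). The alcohol is dehydrogenated in the flask and the anti adduct 11 forms by catalyst control.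

**Step 13.**
- What may go wrong: hydride attacks sulfur (S–O cleavage back to the alcohol) or elimination competes with substitution, because the carbon bearing the sulfonate is beta-branched and flanked by the C5 aryl group.
- Fallback (from 21 back to 23): I2, PPh3 and imidazole convert 21 into (2R,3S,4S,5S)-2,5-bis(Ar)-3-(iodomethyl)-4-methyloxolane F2, and radical deiodination with Bu3SnH and AIBN in toluene at 80 °C gives 23 without an ionic step at the hindered carbon.

**Step 14.**
- What may go wrong: over-reduction by hydrogenolysis of the ring C2–O or C5–O bonds, or epimerisation at these centres on an acidic catalyst surface. Both ring C–O bonds are activated benzylic ethers.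
- Fallback (from 23 directly to 24, no new compound): non-reductive debenzylation with BCl3 and pentamethylbenzene as cation scavenger in CH2Cl2 at −78 °C, which cleaves aryl benzyl ethers by Lewis acid activation and benzyl transfer. The benzyloxy group flanked by two methoxy groups is the most congested and best chelating ether in the molecule, so it should be attacked before the ring oxygen at this temperature.

## Further compounds

F1 | step 9 | methyl (3S,4S)-2-azido-4-Ar-4-(Ar-methoxy)-3-methylbutanoate (C2 epimers) | COC(=O)C(N=[N+]=[N-])[C@H](C)[C@H](OCc1cc(OC)c(OCc2ccccc2)c(OC)c1)c1cc(OC)c(OCc2ccccc2)c(OC)c1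
F0 | step 4 | none | none
F2 | step 13 | (2R,3S,4S,5S)-2,5-bis(Ar)-3-(iodomethyl)-4-methyloxolane | COc1cc([C@H]2O[C@@H](c3cc(OC)c(OCc4ccccc4)c(OC)c3)[C@@H](CI)[C@@H]2C)cc(OC)c1OCc1ccccc1
F0 | step 14 | none | none
A1 | alternative 1 | (E)-1-Ar-2-methylbut-2-en-1-one | C/C=C(\C)C(=O)c1cc(OC)c(OCc2ccccc2)c(OC)c1
A2 | alternative 1 | 1-(Ar-methyl)-trans-2,5-dimethylthiolan-1-ium bromide (one enantiomer; its structure is written without stereodescriptors) | CC1CCC(C)[S+]1Cc1cc(OC)c(OCc2ccccc2)c(OC)c1.[Br-]
A3 | alternative 1 | (2S,3S)-2,5-bis(Ar)-3,4-dimethyl-2,3-dihydrofuran | COc1cc([C@H]2OC(c3cc(OC)c(OCc4ccccc4)c(OC)c3)=C(C)[C@@H]2C)cc(OC)c1OCc1ccccc1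
A4 | alternative 2 | dimethyl (2S,3R)-2-Ar-3-methylcyclopropane-1,1-dicarboxylate (aryl and methyl trans) | COC(=O)C1(C(=O)OC)[C@H](c2cc(OC)c(OCc3ccccc3)c(OC)c2)[C@H]1C
A5 | alternative 2 | dimethyl (2R,4S,5R)-2,5-bis(Ar)-4-methyloxolane-3,3-dicarboxylate (aryl groups cis, C4 methyl cis to C5 aryl) | COc1cc([C@H]2O[C@@H](c3cc(OC)c(OCc4ccccc4)c(OC)c3)[C@@H](C)C2(C(=O)OC)C(=O)OC)cc(OC)c1OCc1ccccc1
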